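## Structural features

The target is a flavanonol methyl ether, a 2,3-dihydro-4H-chromen-4-one. Ring A (the fused benzene, C4a to C8a) carries hydroxyls at C5 and C6 and a methoxy group at C7. Ring C (O1, C2, C3, C4, C4a, C8a) carries the ketone at C4 and a methoxy group at C3. Ring B, a 2,3-dihydroxy-4-methoxyphenyl group, is joined to C2 by a single C–C bond.

C2 and C3 are adjacent stereocentres, both R, so the aryl group and the C3 methoxy group are trans on ring C. Three elements are fragile:
- The benzylic C2–O1 bond lies β to the ketone. It opens by retro-oxa-Michael reaction under base and can ionise under strong acid, because ring B is a para-methoxy, ortho-oxygenated donor.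
- The C3–H bond α to the ketone allows epimerisation or dehydrogenation to the flavonol.
- The two catechol units are easily oxidised once free.

The real difficulty is twofold. Seven peripheral oxygens must be sorted into four free hydroxyls, two aryl methyl ethers and one aliphatic methyl ether, and the configuration at C2 and C3 must be set on a ring that can racemise by ring opening. The C5 hydroxyl is peri to the C4 carbonyl and can be released from a methyl ether by chelation, so ring A can come from a mirror-symmetric 3,5-dimethoxyphenol.

The key step exploits the position of C4 as a carbonyl carbon between C4a and C3, with O1 (on C8a, ortho to C4a) and C2 completing ring C. An ortho-iodophenol supplies C4a–I and C8a–OH, carbon monoxide supplies C4, and a ring B arylalkyne supplies C3 and C2.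

## Logic of the disconnections

**20 to 19.** The four O–H bonds of 20 are traced back to three O–benzyl bonds (at O6, O2' and O3') and one O–methyl bond at O5. The catechols must be masked through the metal-catalysed and oxidative steps, and the O5 methyl is the one ether that chelation to the C4 carbonyl can single out. The gain is a fully capped precursor whose ring A derives from a symmetric unit. The forward step must cleave four ethers, spare three methyl ethers and the C2–O1 bond, and use no base.

**19 to 18.** The O–CH3 bond at C3 is cut. With every phenol capped, the C3 hydroxyl of 18 is the only nucleophilic oxygen, so chemoselectivity is automatic. The forward step must alkylate without forming an alkoxide or enolate, since either would open ring C or epimerise C3.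

**18 to 15.** The C3–O bond is cut. C3 is α to the ketone, so the oxygen can be delivered to an enol derivative, and the C2 aryl group decides the face. This removes one stereocentre. The forward step must form the enol derivative without a free enolate and bring the oxidant in anti to the aryl group.

**15 to 13.** The C2–H and C3–H bonds are removed, which takes away the last stereocentre and leaves a flat, robust pyranone. The forward step must deliver hydride to one enantioface of C2, in the 1,4 sense only.

**13 to 5, 9 and 10.** The C4a–C4, C4–C3 and O1–C2 bonds are cut. This dissolves ring C into three simple pieces with no stereochemical content. The forward step must insert 10 before the alkyne couples, and close the six-membered ring and not the five-membered one.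

**5 to 4, 2 and 1.** The C–I bond is cut first; the two open ring positions of 4 are equivalent, so only mono-substitution has to be controlled. The phenolic C–O bond of 4 is traced to the formyl C–C bond of 2 (oxidative aryl migration), and the O–benzyl bond of 2 leads to 1.

**9 to 7, 8 and 6.** The alkyne is traced to the aldehyde carbon of 7 plus one carbon from 8. The two O–benzyl bonds of 7 lead to 6. The forward homologation must tolerate two ortho and meta benzyl ethers and use only mild base.

## Other disconnections considered

**Alternative 1:** The cut is through C2–C3 and the C3–O(methyl) bond of an open-chain form of ring C, with O1–C2 closed afterwards.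
- Forward key step: Rh2(OAc)4 decomposes diazoketone A2 to a carbenoid. Methanol A3 adds to give an oxonium ylide, and a chiral phosphoric acid steers its aldol-type capture by aldehyde 7 to give aldol A1. Fluoride would then free phenol A4, and Mitsunobu closure with inversion at the carbinol carbon would lead to 19, followed by step 10.
- In favour: the C3 methoxy group and both stereocentres arrive in the C–C bond-forming step. Hydroxylation and O-methylation of an enolisable ketone are avoided, which is better than the chosen plan on this point. Three steps follow the key step instead of four, and no pressurised CO is needed.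
- Against: capture by the aldehyde must outrun the 1,2-proton shift that gives plain O–H insertion, and 7 is an electron-rich, ortho-substituted and therefore weak electrophile. The acceptor-only carbenoid from A2 is flanked by ortho methoxy and silyloxy oxygens that can attack it intramolecularly. Relative and absolute configuration must both be controlled in one event. The Mitsunobu closure acts on a benzylic carbon that ionises easily, so inversion may not be clean. A2 needs a diazomethane-type acylation of a hindered benzoic acid, roughly six steps from 1.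
- Comparison: on structure the two plans share the protecting-group pattern and the last step, so the deprotection risk is equal. On mechanism the chosen plan separates a stereochemically undemanding ring construction from stereocontrol, whereas this alternative concentrates every selectivity in one step. On step economy the longest line is estimated at about ten steps against eight.

**Alternative 2:** The cut is the aryl ether bond O1–C8a.
- Forward key step: Ag2O oxidises the free catechol of open-chain ketone A6 to ortho-quinone A7. The benzylic hydroxyl adds to C8a, which is the β-position of both the C5 quinone carbonyl and the C4 ketone (6-endo-trig). Tautomerisation restores the aromatic ring, and Na2S2O4 work-up returns re-oxidised material to chromanone A5. Hydrogenolysis of the two benzyl ethers would then give 20.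
- In favour: the 5,6-dihydroxy pattern appears directly. No C5 methyl ether has to be removed and no Lewis acid comes near the C2–O1 bond, which is better than the chosen plan. Only one neutral step follows the key step, and ring A needs no halogen.
- Against: the stereochemical problem is moved, not solved. A6 requires an enantio- and diastereoselective aldol of an α-methoxy ketone with 7, and such a β-hydroxy ketone can undergo retro-aldol cleavage or C3 enolisation under the oxidising, weakly basic conditions. A secondary alcohol is a weak nucleophile toward a short-lived quinone, so intermolecular addition, addition at C8 and dimerisation compete. A5 is more easily oxidised than A6, so over-oxidation threatens. Closure of an alkoxide onto an ortho-quinone to form a chromanone has little close precedent.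
- Comparison: on structure this alternative is the better in economy of oxygenation pattern. On mechanism the chosen plan runs a well-charted metal-catalysed sequence on protected arenes, while this one passes through an unprotected redox-active intermediate. On step economy it is equal or slightly shorter on paper, provided A6 is accessible in four or five steps.

**Alternative 3:** The cut is the C2–C3 bond.
- Forward key step: Rh2(PTTL)4 (enantiomer as required for the 2S product) converts diazoketone A8, in which O1 already carries ring B as a benzylic ether, into a carbenoid at C3. Insertion into the benzylic C–H bond next to O1 closes ring C and gives flavanone A9, which is identical with 15.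
- In favour: the same intermediate as in the chosen route is reached with C2 set by the catalyst in the bond-forming event. One step replaces annulation plus asymmetric reduction, which is better on that count. The C–H bond is doubly activated (benzylic and α to oxygen), and no CO is used.
- Against: insertion needs a six-membered transition state, while the ether oxygen is placed for five-membered attack on the carbenoid. That gives an oxonium ylide whose [1,2]-shift of the electron-rich benzylic group would contract the ring. The C5 methoxy oxygen on the other flank is placed equally well. An acceptor-only carbenoid is unselective and can also add to the benzyl arenes. High enantioselectivity with this catalyst class is best established for donor–acceptor carbenoids forming five-membered rings. A8 needs a labile electron-rich benzylic halide and a diazomethane-type step, about six steps before the key step.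
- Comparison: on structure the endgame (steps 8 to 10) is identical, so the plans are equal there. On mechanism the chosen route uses two steps of known type on this substrate class, against one step with a serious chemoselectivity gamble. On step economy the chosen route reaches 15 after five steps in its longest line, against about seven.

Key step: step 6

Assumptions on the chemistry:
- The target is the (2R,3R) isomer, with ring B and the C3 methoxy group trans. The 2S descriptor of 14, 15 and 16 denotes the same spatial arrangement at C2; the letter changes only because C3 outranks the aryl carbon once it bears oxygen.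
- The substitution pattern of 5 maps onto 13 without correction: its C3 methoxy, C4 benzyloxy and C5 methoxy groups become those at C5, C6 and C7 of 13.
- In step 7 the bisphosphine is written as (S). What is meant is the enantiomer that delivers hydride to the Re face of C2 of 13; the antipode is used if the first run shows the opposite sense.

## Route

Step 1
Reactants: 1 syringaldehyde (4-hydroxy-3,5-dimethoxybenzaldehyde)
Product: 2 4-(benzyloxy)-3,5-dimethoxybenzaldehyde
Conditions: BnBr, K2CO3, DMF, 60 °C
Reagents that add atoms: benzyl bromide, BrCc1ccccc1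
Why: Williamson ether synthesis on the phenoxide; the aldehyde has no α-hydrogen and is inert to carbonate.

Step 2
Reactants: 2 4-(benzyloxy)-3,5-dimethoxybenzaldehyde
Product: 4 4-(benzyloxy)-3,5-dimethoxyphenol, via aryl formate 3 (not isolated)
Conditions: mCPBA, CH2Cl2, 0 °C to rt; then K2CO3 (cat.), MeOH, rt
Reagents that add atoms: 3-chloroperoxybenzoic acid (mCPBA), OOC(=O)c1cccc(Cl)c1
Why: Baeyer–Villiger (Dakin-type) oxidation in which the electron-rich aryl group migrates in preference to hydrogen; the formate 3 is then methanolysed to the mirror-symmetric phenol.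

Step 3
Reactants: 4 4-(benzyloxy)-3,5-dimethoxyphenol
Product: 5 4-(benzyloxy)-2-iodo-3,5-dimethoxyphenol
Conditions: NIS (1.0 equiv), MeCN, −20 to 0 °C, dark
Reagents that add atoms: N-iodosuccinimide, O=C1CCC(=O)N1I
Why: Electrophilic aromatic iodination; the only two free ring positions are equivalent by symmetry and both ortho to the hydroxyl, so regiochemistry is unambiguous, and one equivalent of reagent at low temperature should hold the reaction at mono-substitution.

Step 4
Reactants: 6 2,3-dihydroxy-4-methoxybenzaldehyde
Product: 7 2,3-bis(benzyloxy)-4-methoxybenzaldehyde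
Conditions: BnBr (2.4 equiv), K2CO3, DMF, 70 °C
Reagents that add atoms: benzyl bromide, BrCc1ccccc1
Why: Double Williamson etherification; warming in DMF is enough to alkylate the hydrogen-bonded C2 hydroxyl as well.

Step 5
Reactants: 7 2,3-bis(benzyloxy)-4-methoxybenzaldehyde; 8 dimethyl (1-diazo-2-oxopropyl)phosphonate
Product: 9 2,3-bis(benzyloxy)-1-ethynyl-4-methoxybenzene
Conditions: K2CO3, MeOH, 0 °C to rt
Reagents that add atoms: dimethyl (1-diazo-2-oxopropyl)phosphonate (8), COP(=O)(OC)C(=[N+]=[N-])C(C)=O
Why: Seyferth–Gilbert homologation in the Ohira–Bestmann form: methanolysis of 8 releases the diazomethylphosphonate anion, which converts the aldehyde through a diazoalkene and 1,2-shift into the terminal alkyne under conditions harmless to benzyl ethers.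

Step 6
Reactants: 5 4-(benzyloxy)-2-iodo-3,5-dimethoxyphenol; 9 2,3-bis(benzyloxy)-1-ethynyl-4-methoxybenzene; 10 carbon monoxide
Product: 13 6-(benzyloxy)-2-[2,3-bis(benzyloxy)-4-methoxyphenyl]-5,7-dimethoxy-4H-chromen-4-one, via ynone 11 (not isolated), via enaminone 12 (not isolated)
Conditions: PdCl2(PPh3)2 (5 mol %), Et2NH (solvent and base), CO (20 bar), 110 °C, autoclave, no copper
Reagents that add atoms: carbon monoxide (10), [C-]#[O+]
Why: This is a carbonylative Sonogashira coupling followed by amine-mediated cyclisation, the known palladium-catalysed three-component route from 2-iodophenols, CO and terminal arylalkynes to flavones. The divalent palladium precatalyst is reduced in the flask to zerovalent palladium, which adds oxidatively to the C4a–I bond of 5; CO inserts into the aryl–palladium bond, the aroylpalladium iodide takes up the acetylide generated from 9 by diethylamine, and reductive elimination gives ynone 11 with the C4a–C4 and C4–C3 bonds in place. Diethylamine then adds to the β-carbon of 11 to give enaminone 12, and the neighbouring phenol displaces the amine at that carbon by addition–elimination, which forms O1–C2 and closes ring C in the six-membered endo mode (6-endo-dig if counted from 11). No stereocentre is created, so no stereocontrol is required. Carbonylative coupling has to win over direct coupling, and the CO pressure, the absence of copper and the fast CO insertion of an electron-rich aryl–palladium bond secure this. Six-membered closure has to win over 5-exo closure to the aurone skeleton, and the secondary amine secures this because in 12 the amine-bearing carbon is the only site open to the phenol. The position of the iodide is beyond doubt because 5 derives from a mirror-symmetric phenol, and the aryl benzyl and methyl ethers are spectators under these conditions.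

Step 7
Reactants: 13 6-(benzyloxy)-2-[2,3-bis(benzyloxy)-4-methoxyphenyl]-5,7-dimethoxy-4H-chromen-4-one
Product: 15 (2S)-6-(benzyloxy)-2-[2,3-bis(benzyloxy)-4-methoxyphenyl]-5,7-dimethoxy-2,3-dihydro-4H-chromen-4-one, via silyl enol ether 14 (not isolated)
Conditions: Cu(OAc)2 (5 mol %), (S)-DTBM-SEGPHOS (5.5 mol %), (EtO)2MeSiH (3 equiv), toluene, 0 °C to rt; then 1 M HCl, THF, 0 °C
Reagents that add atoms: none
Why: Ligand-controlled asymmetric conjugate reduction with CuH, a reaction type known for 2-substituted chromones and β,β-disubstituted enones: the silane reduces Cu(OAc)2 to a bisphosphine-bound monovalent copper hydride that delivers hydride to the Re face of C2, and the copper enolate is silylated to 14, which shields the ketone from 1,2-reduction until mild acid releases 15. The C2 stereocentre is set by the chiral ligand, and no proton source is added so that the enol silane persists to the work-up.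

Step 8
Reactants: 15 (2S)-6-(benzyloxy)-2-[2,3-bis(benzyloxy)-4-methoxyphenyl]-5,7-dimethoxy-2,3-dihydro-4H-chromen-4-one
Product: 18 (2R,3R)-6-(benzyloxy)-2-[2,3-bis(benzyloxy)-4-methoxyphenyl]-3-hydroxy-5,7-dimethoxy-2,3-dihydro-4H-chromen-4-one, via trimethylsilyl enol ether 16 (not isolated), via 3-silyloxy ketone 17 (not isolated)
Conditions: TMSOTf, Et3N, CH2Cl2, 0 °C; then mCPBA, CH2Cl2, −20 to 0 °C; then 1 M HCl, THF, 0 °C
Reagents that add atoms: 3-chloroperoxybenzoic acid (mCPBA), OOC(=O)c1cccc(Cl)c1
Why: Rubottom oxidation: soft enolisation gives 16 without a free enolate, so the O1 phenoxide is not expelled and C2 is untouched; the peracid attacks the C3=C4 bond from the face opposite the C2 aryl group and 1,4-silyl migration gives 17 with the new C3–O bond trans to the aryl group (3R), after which dilute acid frees the alcohol. The C3 stereocentre is set by substrate control from C2.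

Step 9
Reactants: 18 (2R,3R)-6-(benzyloxy)-2-[2,3-bis(benzyloxy)-4-methoxyphenyl]-3-hydroxy-5,7-dimethoxy-2,3-dihydro-4H-chromen-4-one
Product: 19 (2R,3R)-6-(benzyloxy)-2-[2,3-bis(benzyloxy)-4-methoxyphenyl]-3,5,7-trimethoxy-2,3-dihydro-4H-chromen-4-one
Conditions: Me3OBF4, 1,8-bis(dimethylamino)naphthalene, 4 Å MS, CH2Cl2, 0 °C to rt
Reagents that add atoms: trimethyloxonium tetrafluoroborate, C[O+](C)C.F[B-](F)(F)F
Why: Meerwein O-methylation of the neutral alcohol with a hindered, non-nucleophilic amine as proton acceptor; no alkoxide or enolate is formed, so neither retro-oxa-Michael opening of ring C nor epimerisation at C3 is expected, and all phenols are capped.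

Step 10
Reactants: 19 (2R,3R)-6-(benzyloxy)-2-[2,3-bis(benzyloxy)-4-methoxyphenyl]-3,5,7-trimethoxy-2,3-dihydro-4H-chromen-4-one
Product: 20 (2R,3R)-2-(2,3-dihydroxy-4-methoxyphenyl)-5,6-dihydroxy-3,7-dimethoxy-2,3-dihydro-4H-chromen-4-one (CNP0075602.1)
Conditions: BCl3 (excess), C6HMe5, CH2Cl2, −78 to 0 °C; then H2O
Reagents that add atoms: none
Why: Lewis-acid ether cleavage: BCl3 with pentamethylbenzene as cation scavenger removes the three aryl benzyl groups at low temperature, and on warming the six-membered boron chelate between the C4 carbonyl and O5 directs chloride to the C5 methyl group only. The C7, C4' and aliphatic C3 methyl ethers lack this activation, and the base-free medium leaves both stereocentres in place.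

## Compound list

1 | syringaldehyde (4-hydroxy-3,5-dimethoxybenzaldehyde) | COc1cc(C=O)cc(OC)c1O | starting material
2 | 4-(benzyloxy)-3,5-dimethoxybenzaldehyde | COc1cc(C=O)cc(OC)c1OCc1ccccc1 | intermediate
3 | 4-(benzyloxy)-3,5-dimethoxyphenyl formate | COc1cc(OC=O)cc(OC)c1OCc1ccccc1 | intermediate
4 | 4-(benzyloxy)-3,5-dimethoxyphenol | COc1cc(O)cc(OC)c1OCc1ccccc1 | intermediate
5 | 4-(benzyloxy)-2-iodo-3,5-dimethoxyphenol | COc1cc(O)c(I)c(OC)c1OCc1ccccc1 | intermediate
6 | 2,3-dihydroxy-4-methoxybenzaldehyde | COc1ccc(C=O)c(O)c1O | starting material
7 | 2,3-bis(benzyloxy)-4-methoxybenzaldehyde | COc1ccc(C=O)c(OCc2ccccc2)c1OCc1ccccc1 | intermediate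
8 | dimethyl (1-diazo-2-oxopropyl)phosphonate | COP(=O)(OC)C(=[N+]=[N-])C(C)=O | starting material
9 | 2,3-bis(benzyloxy)-1-ethynyl-4-methoxybenzene | C#Cc1ccc(OC)c(OCc2ccccc2)c1OCc1ccccc1 | intermediate
10 | carbon monoxide | [C-]#[O+] | starting material
11 | 1-[3-(benzyloxy)-6-hydroxy-2,4-dimethoxyphenyl]-3-[2,3-bis(benzyloxy)-4-methoxyphenyl]prop-2-yn-1-one | COc1ccc(C#CC(=O)c2c(O)cc(OC)c(OCc3ccccc3)c2OC)c(OCc2ccccc2)c1OCc1ccccc1 | intermediate
12 | (2E)-1-[3-(benzyloxy)-6-hydroxy-2,4-dimethoxyphenyl]-3-[2,3-bis(benzyloxy)-4-methoxyphenyl]-3-(diethylamino)prop-2-en-1-one (geometry assumed; either isomer closes) | CCN(CC)/C(=C/C(=O)c1c(O)cc(OC)c(OCc2ccccc2)c1OC)c1ccc(OC)c(OCc2ccccc2)c1OCc1ccccc1 | intermediate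
13 | 6-(benzyloxy)-2-[2,3-bis(benzyloxy)-4-methoxyphenyl]-5,7-dimethoxy-4H-chromen-4-one | COc1ccc(-c2cc(=O)c3c(OC)c(OCc4ccccc4)c(OC)cc3o2)c(OCc2ccccc2)c1OCc1ccccc1 | intermediate
14 | (2S)-6-(benzyloxy)-2-[2,3-bis(benzyloxy)-4-methoxyphenyl]-4-{[diethoxy(methyl)silyl]oxy}-5,7-dimethoxy-2H-chromene | COc1ccc([C@H]2Oc3cc(OC)c(OCc4ccccc4)c(OC)c3C(O[Si](C)(OCC)OCC)=C2)c(OCc2ccccc2)c1OCc1ccccc1 | intermediate
15 | (2S)-6-(benzyloxy)-2-[2,3-bis(benzyloxy)-4-methoxyphenyl]-5,7-dimethoxy-2,3-dihydro-4H-chromen-4-one | COc1ccc([C@H]2Oc3cc(OC)c(OCc4ccccc4)c(OC)c3C(=O)C2)c(OCc2ccccc2)c1OCc1ccccc1 | intermediate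
16 | (2S)-6-(benzyloxy)-2-[2,3-bis(benzyloxy)-4-methoxyphenyl]-5,7-dimethoxy-4-[(trimethylsilyl)oxy]-2H-chromene | COc1ccc([C@H]2Oc3cc(OC)c(OCc4ccccc4)c(OC)c3C(O[Si](C)(C)C)=C2)c(OCc2ccccc2)c1OCc1ccccc1 | intermediate
17 | (2R,3R)-6-(benzyloxy)-2-[2,3-bis(benzyloxy)-4-methoxyphenyl]-5,7-dimethoxy-3-[(trimethylsilyl)oxy]-2,3-dihydro-4H-chromen-4-one | COc1ccc([C@H]2Oc3cc(OC)c(OCc4ccccc4)c(OC)c3C(=O)[C@@H]2O[Si](C)(C)C)c(OCc2ccccc2)c1OCc1ccccc1 | intermediate
18 | (2R,3R)-6-(benzyloxy)-2-[2,3-bis(benzyloxy)-4-methoxyphenyl]-3-hydroxy-5,7-dimethoxy-2,3-dihydro-4H-chromen-4-one | COc1ccc([C@H]2Oc3cc(OC)c(OCc4ccccc4)c(OC)c3C(=O)[C@@H]2O)c(OCc2ccccc2)c1OCc1ccccc1 | intermediate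
19 | (2R,3R)-6-(benzyloxy)-2-[2,3-bis(benzyloxy)-4-methoxyphenyl]-3,5,7-trimethoxy-2,3-dihydro-4H-chromen-4-one | COc1ccc([C@H]2Oc3cc(OC)c(OCc4ccccc4)c(OC)c3C(=O)[C@@H]2OC)c(OCc2ccccc2)c1OCc1ccccc1 | intermediate
20 | (2R,3R)-2-(2,3-dihydroxy-4-methoxyphenyl)-5,6-dihydroxy-3,7-dimethoxy-2,3-dihydro-4H-chromen-4-one | COc1ccc([C@H]2Oc3cc(OC)c(O)c(O)c3C(=O)[C@@H]2OC)c(O)c1O | target

## Step count and least certain steps

Total step count: 10. Longest linear sequence: 8 (steps 1, 2, 3, 6, 7, 8, 9, 10); the ring B branch (steps 4 and 5) joins at step 6.

**Step 6 (key step).**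
- What may go wrong: the aroylpalladium intermediate may be intercepted by diethylamine (aminocarbonylation), coupling may occur without CO insertion, and oxidative addition may be slow at an iodide flanked by two oxygen substituents, which allows reductive deiodination.
- Fallback: it sets out from 4 and 9 and returns to the route at 11. Magnesium-mediated ortho-formylation of 4 (MgCl2, Et3N, paraformaldehyde, MeCN, reflux) should give 3-(benzyloxy)-6-hydroxy-2,4-dimethoxybenzaldehyde F1. Its phenol is masked as the magnesium phenoxide with i-PrMgCl, and the lithium acetylide of 9 (n-BuLi, THF, −78 °C) is added to give rac-1-[3-(benzyloxy)-6-hydroxy-2,4-dimethoxyphenyl]-3-[2,3-bis(benzyloxy)-4-methoxyphenyl]prop-2-yn-1-ol F2. MnO2 in CH2Cl2 oxidises F2 to 11, which is closed to 13 through 12 with Et2NH in EtOH as in the second half of step 6.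

**Step 7.**
- What may go wrong: hydride transfer may be slow, because C2 is the β-carbon of a vinylogous ester and is shielded by the twisted, ortho-substituted ring B. Without a proton source, turnover of the copper enolate by the silane may lag. Facial discrimination may be incomplete.
- Fallback: it sets out from 13 and returns at 15. Conjugate reduction with LiBH(s-Bu)3 (THF, −78 °C) should give rac-6-(benzyloxy)-2-[2,3-bis(benzyloxy)-4-methoxyphenyl]-5,7-dimethoxy-2,3-dihydro-4H-chromen-4-one F3. Kinetic resolution by asymmetric transfer hydrogenation (RhCl(C5Me5)[(R,R)-TsDPEN], HCO2H/Et3N, EtOAc, rt) is expected to reduce the 2R ketone to the cis alcohol (2R,4R)-6-(benzyloxy)-2-[2,3-bis(benzyloxy)-4-methoxyphenyl]-5,7-dimethoxy-3,4-dihydro-2H-chromen-4-ol F4 and leave 15, at the cost of half the material.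

**Step 8.**
- What may go wrong: the 3-chlorobenzoic acid formed may hydrolyse the enol silane back to the ketone before it is oxidised. Facial selectivity may erode, and the product may be dehydrogenated to the flavonol. The peracid may also oxidise the electron-rich arenes.
- Fallback: it sets out from 15 and returns at 18. Soft enolisation with TBSOTf and Et3N should give the isolable enol ether tert-butyl({(2S)-6-(benzyloxy)-2-[2,3-bis(benzyloxy)-4-methoxyphenyl]-5,7-dimethoxy-2H-chromen-4-yl}oxy)dimethylsilane F5. Osmium-catalysed dihydroxylation (K2OsO2(OH)4 cat., N-methylmorpholine N-oxide, acetone/H2O, 0 °C) adds to the enol double bond anti to the aryl group. Hydrolysis of the osmate and collapse of the silyl hemiketal give 18 in a neutral medium.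

**Step 10.**
- What may go wrong: the C2–O1 bond may ionise. It is a para-methoxybenzylic aryl ether made a better leaving group by boron chelation at the C4 carbonyl. Ionisation would cause ring opening, capture by the scavenger or epimerisation at C2. Cleavage of the C5 methyl may be incomplete, or further methyl ethers may be lost.
- Fallback: it sets out from 19 and returns at 20 in two orthogonal operations. MgI2·OEt2 (toluene/Et2O, 50 °C) should remove only the chelated C5 methyl and give (2R,3R)-6-(benzyloxy)-2-[2,3-bis(benzyloxy)-4-methoxyphenyl]-5-hydroxy-3,7-dimethoxy-2,3-dihydro-4H-chromen-4-one F6. Hydrogenolysis (H2, Pd/C, EtOAc, rt) then removes the three benzyl groups under neutral conditions.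

## Further compounds

F1 | step 6 | 3-(benzyloxy)-6-hydroxy-2,4-dimethoxybenzaldehyde | COc1cc(O)c(C=O)c(OC)c1OCc1ccccc1
F2 | step 6 | rac-1-[3-(benzyloxy)-6-hydroxy-2,4-dimethoxyphenyl]-3-[2,3-bis(benzyloxy)-4-methoxyphenyl]prop-2-yn-1-ol | COc1ccc(C#CC(O)c2c(O)cc(OC)c(OCc3ccccc3)c2OC)c(OCc2ccccc2)c1OCc1ccccc1
F3 | step 7 | rac-6-(benzyloxy)-2-[2,3-bis(benzyloxy)-4-methoxyphenyl]-5,7-dimethoxy-2,3-dihydro-4H-chromen-4-one | COc1ccc(C2Oc3cc(OC)c(OCc4ccccc4)c(OC)c3C(=O)C2)c(OCc2ccccc2)c1OCc1ccccc1
F4 | step 7 | (2R,4R)-6-(benzyloxy)-2-[2,3-bis(benzyloxy)-4-methoxyphenyl]-5,7-dimethoxy-3,4-dihydro-2H-chromen-4-ol | COc1ccc([C@@H]2Oc3cc(OC)c(OCc4ccccc4)c(OC)c3[C@H](O)C2)c(OCc2ccccc2)c1OCc1ccccc1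
F5 | step 8 | tert-butyl({(2S)-6-(benzyloxy)-2-[2,3-bis(benzyloxy)-4-methoxyphenyl]-5,7-dimethoxy-2H-chromen-4-yl}oxy)dimethylsilane | COc1ccc([C@H]2Oc3cc(OC)c(OCc4ccccc4)c(OC)c3C(O[Si](C)(C)C(C)(C)C)=C2)c(OCc2ccccc2)c1OCc1ccccc1
F6 | step 10 | (2R,3R)-6-(benzyloxy)-2-[2,3-bis(benzyloxy)-4-methoxyphenyl]-5-hydroxy-3,7-dimethoxy-2,3-dihydro-4H-chromen-4-one | COc1ccc([C@H]2Oc3cc(OC)c(OCc4ccccc4)c(O)c3C(=O)[C@@H]2OC)c(OCc2ccccc2)c1OCc1ccccc1
A1 | alternative 1 | (2R,3S)-1-[3-(benzyloxy)-2,4-dimethoxy-6-{[tri(propan-2-yl)silyl]oxy}phenyl]-3-[2,3-bis(benzyloxy)-4-methoxyphenyl]-3-hydroxy-2-methoxypropan-1-one | COc1ccc([C@H](O)[C@@H](OC)C(=O)c2c(OC)c(OCc3ccccc3)c(OC)cc2O[Si](C(C)C)(C(C)C)C(C)C)c(OCc2ccccc2)c1OCc1ccccc1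
A2 | alternative 1 | 1-[3-(benzyloxy)-2,4-dimethoxy-6-{[tri(propan-2-yl)silyl]oxy}phenyl]-2-diazoethan-1-one | [N-]=[N+]=CC(=O)c1c(OC)c(OCc2ccccc2)c(OC)cc1O[Si](C(C)C)(C(C)C)C(C)C
A3 | alternative 1 | methanol | CO
A4 | alternative 1 | (2R,3S)-1-[3-(benzyloxy)-6-hydroxy-2,4-dimethoxyphenyl]-3-[2,3-bis(benzyloxy)-4-methoxyphenyl]-3-hydroxy-2-methoxypropan-1-one | COc1ccc([C@H](O)[C@@H](OC)C(=O)c2c(OC)c(OCc3ccccc3)c(OC)cc2O)c(OCc2ccccc2)c1OCc1ccccc1
A5 | alternative 2 | (2R,3R)-2-[2,3-bis(benzyloxy)-4-methoxyphenyl]-5,6-dihydroxy-3,7-dimethoxy-2,3-dihydro-4H-chromen-4-one | COc1ccc([C@H]2Oc3cc(OC)c(O)c(O)c3C(=O)[C@@H]2OC)c(OCc2ccccc2)c1OCc1ccccc1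
A6 | alternative 2 | (2R,3R)-3-[2,3-bis(benzyloxy)-4-methoxyphenyl]-1-(2,3-dihydroxy-4-methoxyphenyl)-3-hydroxy-2-methoxypropan-1-one | COc1ccc([C@@H](O)[C@@H](OC)C(=O)c2ccc(OC)c(O)c2O)c(OCc2ccccc2)c1OCc1ccccc1
A7 | alternative 2 | 3-{(2R,3R)-3-[2,3-bis(benzyloxy)-4-methoxyphenyl]-3-hydroxy-2-methoxypropanoyl}-6-methoxycyclohexa-3,5-diene-1,2-dione | COc1ccc([C@@H](O)[C@@H](OC)C(=O)C2=CC=C(OC)C(=O)C2=O)c(OCc2ccccc2)c1OCc1ccccc1
A8 | alternative 3 | 1-[3-(benzyloxy)-6-{[2,3-bis(benzyloxy)-4-methoxyphenyl]methoxy}-2,4-dimethoxyphenyl]-2-diazoethan-1-one | [N-]=[N+]=CC(=O)c1c(OC)c(OCc2ccccc2)c(OC)cc1OCc1ccc(OC)c(OCc2ccccc2)c1OCc1ccccc1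
A9 | alternative 3 | (2S)-6-(benzyloxy)-2-[2,3-bis(benzyloxy)-4-methoxyphenyl]-5,7-dimethoxy-2,3-dihydro-4H-chromen-4-one | COc1ccc([C@H]2Oc3cc(OC)c(OCc4ccccc4)c(OC)c3C(=O)C2)c(OCc2ccccc2)c1OCc1ccccc1
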